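## Retrosynthetic overview
1. Cut the C4–C2′ methine–naphthyl bond in the Friedel–Crafts sense. This gives 8-methoxy-1-naphthol (ortho nucleophile) and (1S)-5-methoxytetralin-1,4-diol (source of the methoxy-stabilised C4 cation). C4 (R, trans to C1) is set in this union.
2. Both partners come from one ketone, 8-methoxy-1-tetralone. Dehydrogenation gives the naphthol. Enantioselective C4–H hydroxylation (sets the future C1, S) followed by C=O reduction gives the diol.
3. 8-Methoxy-1-tetralone comes from a four-to-six ring expansion of 1-(2-methoxyphenyl)cyclobutanol: alkoxy-radical β-scission, then re-closure on the free ortho carbon.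
4. The cyclobutanol comes from anisole (ortho-lithiation) and cyclobutanone.
5. Ring order: the anisole rings are bought. The second six-membered ring of each half is made once by the ring expansion and used twice. No ring is formed after that.

Assumption: the antipode of the chiral catalyst in step 4 is written as expected from the closest analogues. If a test run shows the opposite sense, the mirror-image catalyst is used and nothing else changes. In step 6 whichever catalyst antipode proves matched in a test run is taken.

## Route

Step 1
Reactants: 1 anisole; 2 cyclobutanone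
Product: 4 1-(2-methoxyphenyl)cyclobutan-1-ol, via 2-lithioanisole 3 (not isolated)
Conditions: n-BuLi (1.1 equiv), TMEDA (1.1 equiv), Et2O, 0 °C to rt, 2 h; then 2, −78 °C to rt; H2O quench
Reagents that add atoms: none
Why: Directed ortho-lithiation of anisole followed by 1,2-addition of the aryllithium to the strained, highly electrophilic cyclobutanone; no stereocenter is formed.

Step 2
Reactants: 4 1-(2-methoxyphenyl)cyclobutan-1-ol
Product: 6 8-methoxy-3,4-dihydronaphthalen-1(2H)-one (8-methoxy-1-tetralone), via 4-(2-methoxyphenyl)-4-oxobutyl radical 5 (not isolated)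
Conditions: AgNO3 (20 mol %), K2S2O8 (2 equiv), CH2Cl2/H2O 1:1, 30 °C, 12 h
Reagents that add atoms: none
Why: Oxidative radical ring expansion of a 1-arylcyclobutanol: persulfate-generated divalent silver oxidises the tertiary alcohol to an alkoxy radical, strain-driven β-scission gives primary radical 5, and 5 closes in a six-membered mode on the only free ortho carbon of the aryl ketone and is re-aromatised by a second one-electron oxidation (homolytic aromatic substitution), so the four-membered ring becomes the six-membered tetralone ring with the methoxy group peri to C=O; no stereocenter is formed.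

The batch of 6 is split about 1:1 between steps 3 and 4.

Step 3
Reactants: 6 8-methoxy-1-tetralone
Product: 8 8-methoxynaphthalen-1-ol, via 8-methoxynaphthalen-1(4H)-one 7 (not isolated)
Conditions: Pd(O2CCF3)2 (5 mol %), 2-(dimethylamino)pyridine (10 mol %), TsOH·H2O (20 mol %), O2 (1 atm), DMSO, 80 °C
Reagents that add atoms: none
Why: Aerobic palladium-catalysed α,β-dehydrogenation of a cyclic ketone: the divalent palladium enolate undergoes β-hydride elimination to dienone 7, which tautomerises irreversibly to the naphthol, and the aryl methyl ether is inert.

Step 4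
Reactants: 6 8-methoxy-1-tetralone
Product: 9 (4S)-4-hydroxy-8-methoxy-3,4-dihydronaphthalen-1(2H)-one
Conditions: Mn(OTf)2[(S,S)-pdp] (1 mol %; pdp = N,N′-bis(2-pyridylmethyl)-2,2′-bipyrrolidine), 30% aq H2O2 (1.2 equiv, syringe pump), 2-ethylhexanoic acid (5 equiv), CF3CH2OH, −30 °C; stop at about 70% conversion, recover 6; recrystallise 9 if ee needs raising
Reagents that add atoms: hydrogen peroxide, OO
Why: Catalytic enantioselective benzylic C–H hydroxylation (hydrogen-atom abstraction and oxygen rebound at a chiral manganese-oxo species): C4–H2 is the only benzylic methylene, the C2 and C3 hydrogens are deactivated by the carbonyl, the fluorinated alcohol hydrogen-bonds to the product carbinol and slows over-oxidation, and the chiral pocket selects the pro-S hydrogen, which sets the (S)-carbinol that becomes C1 of the target.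

Step 5
Reactants: 9 (4S)-4-hydroxy-8-methoxy-1-tetralone
Product: 10 (1S)-5-methoxy-1,2,3,4-tetrahydronaphthalene-1,4-diol (mixture of both C4 epimers, used as such)
Conditions: NaBH4 (1 equiv), MeOH, 0 °C, 30 min; aq NaHCO3 work-up
Reagents that add atoms: none
Why: Borohydride 1,2-reduction of an aryl ketone; the (S)-carbinol is untouched, and the new carbinol center needs no control because ionisation erases it in step 6.

Step 6
Reactants: 10 (1S)-5-methoxytetralin-1,4-diol; 8 8-methoxynaphthalen-1-ol
Product: 12 (1S,4R)-4-(1-hydroxy-8-methoxynaphthalen-2-yl)-5-methoxy-1,2,3,4-tetrahydronaphthalen-1-ol (1,4-trans), via (4S)-4-hydroxy-8-methoxy-1,2,3,4-tetrahydronaphthalen-1-ylium 11 (not isolated)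
Conditions: 8 (1.5 equiv), 3,3′-bis(2,4,6-triisopropylphenyl)-1,1′-binaphthyl-2,2′-diyl N-triflylphosphoramide (5 mol %; the enantiomer matched with 10), 5 Å MS, toluene/CH2Cl2 3:1, slow addition of 10, −20 to 0 °C
Reagents that add atoms: none
Why: Proposed new method: a stereoconvergent, ortho-selective dehydrative Friedel–Crafts alkylation under chiral strong Brønsted acid catalysis, in which the acid ionises only the C4–OH (ortho-methoxy-stabilised, whereas the C1–OH sits meta to OMe and stays), both C4 epimers of 10 collapse to the same planar cation 11 held as a contact ion pair, the phosphoramidate P=O accepts the naphthol O–H so that C2′ rather than C4′ faces the cation and the proton is handed back on re-aromatisation, and pseudoaxial attack anti to the pseudoaxial C1–OH (matched with the catalyst pocket) gives the trans (4R) center; the closest known reaction type is the chiral phosphoric acid-catalysed Friedel–Crafts alkylation of naphthols and indoles by quinone methides or diarylcarbinols, which has not been shown for a simple O-methylated secondary benzylic cation lacking a hydrogen-bond handle and carrying a second free carbinol.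

## Compound list
1 | anisole | COc1ccccc1 | starting material
2 | cyclobutanone | O=C1CCC1 | starting material
3 | 2-lithioanisole (not isolated) | COc1ccccc1[Li] | intermediate
4 | 1-(2-methoxyphenyl)cyclobutan-1-ol | COc1ccccc1C1(O)CCC1 | intermediate
5 | 4-(2-methoxyphenyl)-4-oxobutyl radical (not isolated) | COc1ccccc1C(=O)CC[CH2] | intermediate
6 | 8-methoxy-3,4-dihydronaphthalen-1(2H)-one | COc1cccc2c1C(=O)CCC2 | intermediate
7 | 8-methoxynaphthalen-1(4H)-one (not isolated) | COc1cccc2c1C(=O)C=CC2 | intermediate
8 | 8-methoxynaphthalen-1-ol | COc1cccc2cccc(O)c12 | intermediate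
9 | (4S)-4-hydroxy-8-methoxy-3,4-dihydronaphthalen-1(2H)-one | COc1cccc2c1C(=O)CC[C@@H]2O | intermediate
10 | (1S)-5-methoxy-1,2,3,4-tetrahydronaphthalene-1,4-diol, both C4 epimers | COc1cccc2c1C(O)CC[C@@H]2O | intermediate
11 | (4S)-4-hydroxy-8-methoxy-1,2,3,4-tetrahydronaphthalen-1-ylium (not isolated) | COc1cccc2c1[CH+]CC[C@@H]2O | intermediate
12 | (1S,4R)-4-(1-hydroxy-8-methoxynaphthalen-2-yl)-5-methoxy-1,2,3,4-tetrahydronaphthalen-1-ol, 1,4-trans | COc1cccc2c1[C@@H](c1ccc3cccc(OC)c3c1O)CC[C@@H]2O | target

## Count
Total steps: 6. Longest linear sequence: 5 (steps 1, 2, 4, 5, 6); step 3 is the side branch from 6.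

## Steps most likely to fail

**Step 6 (the new step).**
- Risks: para attack at C4′ of the naphthol; formation of the cis isomer; proton loss from 11 followed by loss of the second water, which aromatises the electrophile.
- Fallback (known chemistry): it sets out from 8 and 10 and comes back at 12. Regiocontrol comes from a para-blocking bromide and stereocontrol from the substrate alone.
- NBS (1 equiv, MeCN, −20 °C) brominates 8 para to the hydroxyl and gives 4-bromo-8-methoxynaphthalen-1-ol F5.
- Ordinary acid-catalysed dehydrative benzylation of F5 with 10 (TsOH·H2O 10 mol %, CH2Cl2/HFIP, 0 °C) can only occur at C2′. It gives (1S,4R)-4-(4-bromo-1-hydroxy-8-methoxynaphthalen-2-yl)-5-methoxy-1,2,3,4-tetrahydronaphthalen-1-ol F6 as the expected major trans isomer. The cis isomer is removed by chromatography; because C1 is already enantiopure, this is a diastereomer separation.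
- Hydrodebromination (H2 1 atm, Pd/C, NaOAc, MeOH, rt) then gives 12.

**Step 4.**
- Risks: moderate ee; over-oxidation to the 1,4-dione or hydroquinone manifold; O-demethylation.
- Fallback: it sets out from 6 and comes back at 9. The catalytic asymmetric C–H oxidation is replaced by halogenation, substitution and enzymatic resolution.
- Wohl–Ziegler bromination (NBS, AIBN, PhCF3, reflux) gives rac-4-bromo-8-methoxy-3,4-dihydronaphthalen-1(2H)-one F2.
- Silver-assisted hydrolysis (AgNO3, acetone/H2O, rt) gives rac-4-hydroxy-8-methoxy-3,4-dihydronaphthalen-1(2H)-one F3.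
- Kinetic resolution with Candida antarctica lipase B and vinyl acetate (MTBE, 30 °C, about 52% conversion) acylates the R enantiomer to (1R)-5-methoxy-4-oxo-1,2,3,4-tetrahydronaphthalen-1-yl acetate F4. The unreacted alcohol is 9, isolated by chromatography in at most 50% yield.

**Step 2.**
- Risks: acid-induced ionisation of the electron-rich benzylic cyclobutanol; oxidation of the anisole ring; ipso attack at the methoxy-bearing carbon.
- Fallback: it sets out from 4 and comes back at 6. Cleavage and ring closure are separated into two stages.
- Hypoiodite photolysis (PhI(OAc)2, I2, visible light, CH2Cl2, rt) stops the fragmentation at the open chain as 4-iodo-1-(2-methoxyphenyl)butan-1-one F1.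
- The ring is then closed under neutral conditions by peroxide-mediated oxidative radical cyclisation onto the arene (dilauroyl peroxide 1.3 equiv in portions, 1,2-dichloroethane, reflux). Base is avoided because it would turn F1 into the cyclopropyl ketone.

## Further compounds
F1 | step 2 | 4-iodo-1-(2-methoxyphenyl)butan-1-one | COc1ccccc1C(=O)CCCI
F2 | step 4 | rac-4-bromo-8-methoxy-3,4-dihydronaphthalen-1(2H)-one | COc1cccc2c1C(=O)CCC2Br
F3 | step 4 | rac-4-hydroxy-8-methoxy-3,4-dihydronaphthalen-1(2H)-one | COc1cccc2c1C(=O)CCC2O
F4 | step 4 | (1R)-5-methoxy-4-oxo-1,2,3,4-tetrahydronaphthalen-1-yl acetate | COc1cccc2c1C(=O)CC[C@H]2OC(C)=O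
F5 | step 6 | 4-bromo-8-methoxynaphthalen-1-ol | COc1cccc2c(Br)ccc(O)c12
F6 | step 6 | (1S,4R)-4-(4-bromo-1-hydroxy-8-methoxynaphthalen-2-yl)-5-methoxy-1,2,3,4-tetrahydronaphthalen-1-ol | COc1cccc2c1[C@@H](c1cc(Br)c3cccc(OC)c3c1O)CC[C@@H]2O
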